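**Retrosynthetic overview**

1. Last come C15 desilylation, the methylene lactone (loss of AcOH from C13) and the C5 acetate. The 3(2H)-furanone ring (O–C3) arises by transannular 5-endo-dig addition of C10–OH to a C1–C2≡C3 ynone held in a ten-membered ring.
2. The ten-membered carbocycle is closed at C1–C2 by intramolecular Nozaki–Hiyama–Kishi alkynylation. The C8 carbinol comes from 1,3-anti reduction of a β-hydroxy ketone, which in turn comes from reductive opening of a 2-isoxazoline.
3. Key disconnection: the isoxazoline ring, closed by forming C8–C9 and O–C10 in a magnesium-alkoxide-directed nitrile oxide [3+2] cycloaddition that joins the lactone fragment to a C9=C10(C14)–C1 allylic alcohol. Enabling feature: C8–O and C10–O are 1,3-related across the C9 methylene and C10 is a methyl-bearing, oxygenated quaternary carbon, so C8, C9, C10 and the furanone ring oxygen are the C–C–C–O half of an isoxazoline.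
4. The lactone fragment comes from D-mannose diacetonide: sugar C2/C3 become C4/C5 (C15 by formaldehyde aldol, C3≡C2 from the anomeric carbon), C6 by 1,2-induced alkenylchromium addition (butenolide), C7 by trans conjugate addition, C8 from the added vinyl group.
5. Ring order: dioxolane (from the sugar, temporary) → γ-lactone (step 6) → isoxazoline (step 12, temporary) → ten-membered carbocycle (step 15) → furanone (step 21).

Key step: step 12

Remark (locants): C1–C15 are the germacrane locants of the target: C1 furanone C=O, C2 furanone CH, C3 furanone C–O, C4 C(OH)CH2OH, C5 CHOAc, C6 lactone CH–O, C7 ring-fusion CH, C8 CH–O-methacryloyl, C9 CH2, C10 C(CH3)–O, C11/C12/C13 lactone Cα/C=O/=CH2, C14 CH3, C15 CH2OH. In these locants the target is 4S,5S,6S,7R,8R,10R.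

Remark (assumptions): 1, 8 and 16 are taken as commercial. The C1 carbinol of 25, 26–30 and the oxime geometry of 15 are carried as mixtures (left open in the SMILES) because both are destroyed later. C11 in 12–34 is the epimer trans to the C7 substituent and is also destroyed.

**Route**

Step 1
Reactants: 1 2,3:5,6-di-O-isopropylidene-α-D-mannofuranose
Product: 2 2-C-(hydroxymethyl)-2,3:5,6-di-O-isopropylidene-D-mannofuranose (anomers)
Conditions: aq. CH2O (37%), K2CO3, MeOH, 65 °C
Reagents that add atoms: formaldehyde, C=O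
Why: Base-mediated crossed aldol (hydroxymethylation) at sugar C2 of the open aldehyde tautomer; the cis-fused 2,3-acetonide allows re-closure only with the C2–O configuration retained, which fixes the quaternary carbinol carbon that becomes C4 (with C15).

Step 2
Reactants: 2 2-C-(hydroxymethyl)-2,3:5,6-di-O-isopropylidene-D-mannofuranose
Product: 3 2-C-[(tert-butyldiphenylsilyloxy)methyl]-2,3:5,6-di-O-isopropylidene-D-mannofuranose (anomers)
Conditions: TBDPSCl, imidazole, DMF, 0 °C → rt
Reagents that add atoms: tert-butyl(chloro)diphenylsilane, CC(C)(C)[Si](Cl)(c1ccccc1)c1ccccc1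
Why: Silylation should select the primary alcohol over the hindered hemiacetal hydroxyl, and capping this oxygen also blocks retro-aldol loss of formaldehyde in the next basic step.

Step 3
Reactants: 3 2-C-[(tert-butyldiphenylsilyloxy)methyl]-2,3:5,6-di-O-isopropylidene-D-mannofuranose
Product: 4 1,2-dideoxy-3-C-[(tert-butyldiphenylsilyloxy)methyl]-3,4:6,7-di-O-isopropylidene-D-manno-hept-1-ynitol (free 5-OH)
Conditions: dimethyl (1-diazo-2-oxopropyl)phosphonate, K2CO3, MeOH, 0 °C → rt
Reagents that add atoms: dimethyl (1-diazo-2-oxopropyl)phosphonate, CC(=O)C(=[N+]=[N-])P(=O)(OC)OC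
Why: Seyferth–Gilbert homologation in the Ohira–Bestmann form acts on the hydroxy-aldehyde tautomer of the lactol and turns the anomeric carbon into the C3≡C2 alkyne; the α-carbon is quaternary, so it can neither epimerize nor β-eliminate.

Step 4
Reactants: 4 1,2-dideoxy-3-C-[(tert-butyldiphenylsilyloxy)methyl]-3,4:6,7-di-O-isopropylidene-D-manno-hept-1-ynitol
Product: 5 1-C-triisopropylsilyl derivative of 4 (free 5-OH)
Conditions: n-BuLi (2.1 equiv), THF, −78 °C; TIPSCl, −78 °C → rt
Reagents that add atoms: chlorotriisopropylsilane, CC(C)[Si](Cl)(C(C)C)C(C)C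
Why: C-silylation of a lithium acetylide: in the alkoxide/acetylide dianion only the acetylide carbon should react with the bulky chlorosilane, the hindered secondary lithium alkoxide being inert to it; the cap later shields the alkyne from the nitrile oxide and from enolate chemistry.

Step 5
Reactants: 5 1-C-triisopropylsilyl alkynol
Product: 7 C6 aldehyde (cis-dioxolane: C4 carries C≡C–TIPS and CH2OTBDPS, C5 carries CHO cis to the alkynyl group), via triol 6 (not isolated)
Conditions: H5IO6 (2.5 equiv), EtOAc, 0 °C → rt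
Reagents that add atoms: none
Why: Periodic acid hydrolyses the terminal acetonide selectively and then cleaves the liberated 1,2,3-triol twice (Malaprade glycol cleavage), which removes the two surplus sugar carbons and leaves C6 as an aldehyde beside the intact internal acetonide.

Step 6
Reactants: 7 C6 aldehyde; 8 methyl (Z)-3-iodoprop-2-enoate
Product: 10 butenolide (C6 γ-carbon, C7=C11, 5,6-anti), via hydroxy enoate 9 (not isolated)
Conditions: CrCl2 (4 equiv), NiCl2 (2 mol%), DMF, rt; then PPTS (cat.), CH2Cl2, rt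
Reagents that add atoms: none
Why: Nozaki–Hiyama–Kishi alkenylation: the (Z)-alkenylchromium adds to the α-alkoxy aldehyde under 1,2-induction (attack anti to the C5–O bond and away from the quaternary C4), which sets C6 as the 5,6-anti carbinol, and the (Z)-γ-hydroxy enoate lactonizes to the butenolide.

Step 7
Reactants: 10 butenolide
Product: 12 6,7-trans-7-vinyl-11-(hydroxymethyl) γ-lactone, via magnesium enolate 11 (not isolated)
Conditions: CH2=CHMgBr (3 equiv), CuI (1.5 equiv), THF, −78 → −40 °C; then CH2O (THF solution), −78 → −20 °C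
Reagents that add atoms: vinylmagnesium bromide, C=C[Mg]Br; formaldehyde, C=O
Why: Tandem cuprate conjugate addition/aldol: the vinyl group adds to C7 trans to the bulky C6 substituent (sets C7), and the enolate is trapped by formaldehyde trans to the new vinyl group, installing C13 as a hydroxymethyl precursor of the exocyclic methylene.

Step 8
Reactants: 12 7-vinyl-11-(hydroxymethyl) lactone
Product: 13 C13 O-TBS ether of 12
Conditions: TBSCl, imidazole, DMF, rt
Reagents that add atoms: tert-butyl(chloro)dimethylsilane, CC(C)(C)[Si](C)(C)Cl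
Why: Standard silylation of the only free hydroxyl keeps the β-oxygenated lactone inert to the alkoxide base of the key step (a silyloxy group is a poor leaving group for β-elimination).

Step 9
Reactants: 13 C13 O-TBS vinyl lactone
Product: 15 C8 aldoxime (E/Z), via aldehyde 14 (not isolated)
Conditions: OsO4 (2 mol%), NaIO4, 2,6-lutidine, dioxane/H2O, rt; then NH2OH·HCl, NaOAc, EtOH, 0 °C → rt
Reagents that add atoms: hydroxylamine hydrochloride, NO.Cl
Why: Lemieux–Johnson cleavage of the monosubstituted alkene, which the hindered silylalkyne should survive, gives the C8 aldehyde, and this base-sensitive β-acyloxy aldehyde is condensed at once with hydroxylamine to the aldoxime.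

Step 10
Reactants: 16 (4-methoxybenzyloxy)acetaldehyde
Product: 17 rac-1-(4-methoxybenzyloxy)-3-methylbut-3-en-2-ol
Conditions: CH2=C(CH3)MgBr, THF, −78 → 0 °C
Reagents that add atoms: isopropenylmagnesium bromide, C=C(C)[Mg]Br
Why: Grignard addition to the aldehyde delivers the C9=C10(C14) unit next to the carbinol carbon that becomes C1.

Step 11
Reactants: 17 rac-1-(4-methoxybenzyloxy)-3-methylbut-3-en-2-ol
Product: 18 (S)-1-(4-methoxybenzyloxy)-3-methylbut-3-en-2-ol
Conditions: Ti(OiPr)4 (0.2 equiv), L-(+)-diisopropyl tartrate (0.25 equiv), t-BuOOH (0.6 equiv), 4 Å MS, CH2Cl2, −20 °C, stopped at about 55% conversion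
Reagents that add atoms: none
Why: Sharpless kinetic resolution of a secondary allylic alcohol: with L-(+)-tartrate the R enantiomer is epoxidized faster (oxygen delivered anti to the carbinol substituent), so the S alcohol should be recovered unreacted.

Step 12
Reactants: 15 C8 aldoxime; 18 (S)-1-(4-methoxybenzyloxy)-3-methylbut-3-en-2-ol
Product: 21 (10R)-isoxazoline (C8=N, O–C10, C10 methyl, C1 carbinol syn to C10–O, CH2OPMB handle), via hydroximoyl chloride 19 (not isolated), via nitrile oxide 20 (not isolated)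
Conditions: 15, t-BuOCl, CH2Cl2, −78 °C; then added to 18 (1.5 equiv), i-PrOH, EtMgBr, CH2Cl2, 0 °C → rt
Reagents that add atoms: none
Why: t-BuOCl chlorinates the aldoxime, and the bromomagnesium alkoxide of 18 dehydrochlorinates the hydroximoyl chloride and binds the nitrile oxide oxygen, so that the concerted [3+2] cycloaddition runs inside a magnesium chelate; the closest known reaction type is the magnesium-alkoxide-directed nitrile oxide cycloaddition to 2-substituted secondary allylic alcohols. The five-membered isoxazoline closes by suprafacial addition across C9=C10, forming C8–C9 and O–C10 in one event. Oxygen goes to the disubstituted carbon C10 and carbon to the CH2 terminus C9, the normal regiochemistry for 1,1-disubstituted alkenes, reinforced by the alkoxide tether. The new quaternary stereocenter C10 is controlled by the C1 carbinol: in the chelated transition state the allylic hydrogen is inside, the O–Mg bond outside and the CH2OPMB group anti, so oxygen is delivered syn to C1–O and C10 should be R, while C7 is not touched. The step needs the intermolecular alkene to win over the tethered alkyne, and this is secured by the triisopropylsilyl cap and the quaternary C4, which shield both alkyne carbons, and by the magnesium acceleration of the alkene pathway.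

Step 13
Reactants: 21 (10R)-isoxazoline
Product: 23 C1 aldehyde (5-formyl-5-methylisoxazoline, TIPS-alkyne), via diol 22 (not isolated)
Conditions: DDQ, CH2Cl2/pH 7 buffer, 0 °C; then NaIO4, THF/H2O, rt
Reagents that add atoms: none
Why: Oxidative PMB cleavage by DDQ frees the 1,2-diol, and periodate glycol cleavage removes the extra carbon of the directing carbinol, leaving C1 as a non-enolizable aldehyde on the quaternary C10 while the C10–O bond stays protected inside the isoxazoline.

Step 14
Reactants: 23 C1 aldehyde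
Product: 24 iodoalkyne aldehyde
Conditions: AgF, NIS, MeCN, rt, dark
Reagents that add atoms: N-iodosuccinimide, O=C1CCC(=O)N1I
Why: Desilylative iodination of a silylalkyne: fluoride cleaves the C(sp)–Si bond at silver and the silver acetylide is iodinated in situ, the O-silyl ethers on sp3 carbon not being attacked under these neutral conditions.

Step 15
Reactants: 24 iodoalkyne aldehyde
Product: 25 ten-membered propargylic alcohol (cyclodecyne bridged by the isoxazoline, C1 epimers)
Conditions: CrCl2 (10 equiv), NiCl2 (5 mol%), THF, rt, slow addition to 0.002 M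
Reagents that add atoms: none
Why: Intramolecular Nozaki–Hiyama–Kishi alkynylation: the alkynylchromium formed from the iodoalkyne adds chemoselectively to the aldehyde under high dilution and closes the ten-membered carbocycle at C1–C2, with the cis-acetonide and the isoxazoline as turn elements; the C1 configuration is irrelevant.

Step 16
Reactants: 25 ten-membered propargylic alcohol
Product: 26 C1 O-TES ether of 25
Conditions: TESOTf, 2,6-lutidine, CH2Cl2, −78 °C
Reagents that add atoms: triethylsilyl trifluoromethanesulfonate, CC[Si](CC)(CC)OS(=O)(=O)C(F)(F)F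
Why: Silylation of the only free hydroxyl keeps C1 from directing or being acylated in the next three steps.

Step 17
Reactants: 26 C1 O-TES isoxazoline
Product: 27 β-hydroxy ketone (C8 ketone, C10 tertiary alcohol)
Conditions: Mo(CO)6, MeCN/H2O (10:1), 75 °C
Reagents that add atoms: water, O
Why: Mo(CO)6 cleaves the isoxazoline N–O bond reductively and the β-hydroxy imine is hydrolysed in situ, unveiling the C10 tertiary alcohol (the future furanone oxygen) and the C8 carbonyl under neutral conditions that should not epimerize C7.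

Step 18
Reactants: 27 β-hydroxy ketone
Product: 28 8,10-anti diol (8R)
Conditions: Me4NBH(OAc)3, MeCN/AcOH (1:1), −30 °C
Reagents that add atoms: none
Why: Evans–Saksena reduction: the C10 hydroxyl exchanges onto boron and delivers hydride intramolecularly through a six-membered chair transition state, which should give the 1,3-anti diol and thus the 8R carbinol.

Step 19
Reactants: 28 8,10-anti diol
Product: 29 C8 methacrylate
Conditions: methacrylic anhydride, Et3N, DMAP (cat.), CH2Cl2, 0 °C → rt
Reagents that add atoms: methacrylic anhydride, CC(=C)C(=O)OC(=O)C(C)=C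
Why: DMAP-catalysed acylation takes the only secondary alcohol, the tertiary C10 hydroxyl being unreactive.

Step 20
Reactants: 29 C8 methacrylate
Product: 30 C1 propargylic alcohol
Conditions: PPTS, MeOH/CH2Cl2, 0 °C
Reagents that add atoms: none
Why: Mild acidic methanolysis removes the secondary triethylsilyl ether faster than the primary TBS ether, the TBDPS ether or the acetonide.

Step 21
Reactants: 30 C1 propargylic alcohol
Product: 32 3(2H)-furanone (bicyclic core; C4/C5 acetonide, C13 OTBS, C15 OTBDPS), via ynone 31 (not isolated)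
Conditions: Dess–Martin periodinane, NaHCO3, CH2Cl2, rt; then Ph3PAuNTf2 (5 mol%), CH2Cl2, rt
Reagents that add atoms: none
Why: Dess–Martin oxidation gives the ynone, and monovalent gold activates the alkyne for transannular 5-endo-dig addition of C10–OH to C3 (the β-carbon of the ynone), which closes the furanone and the oxygen bridge of the bicyclo[6.2.1] core; the C4 oxygen is tied up in the acetonide and cannot interfere.

Step 22
Reactants: 32 3(2H)-furanone
Product: 33 C4,C5,C13-triol (C15 OTBDPS)
Conditions: TFA/H2O/THF (1:1:4), 0 °C → rt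
Reagents that add atoms: none
Why: Aqueous acid hydrolyses the acetonide and the primary TBS ether, while the TBDPS ether, the esters, the lactone and the vinylogous ester of the furanone should be stable.

Step 23
Reactants: 33 C4,C5,C13-triol
Product: 35 15-O-TBDPS ether of the target (C5 acetate, α-methylene lactone), via diacetate 34 (not isolated)
Conditions: Ac2O, Et3N, DMAP (cat.), CH2Cl2, 0 °C; then DBU, rt
Reagents that add atoms: acetic anhydride, CC(=O)OC(C)=O
Why: Acetylation takes the primary C13 and secondary C5 hydroxyls but not the tertiary C4 hydroxyl, and DBU then eliminates acetic acid from the β-acetoxy lactone (E1cB) to unveil the α-methylene lactone.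

Step 24
Reactants: 35 15-O-TBDPS ether of the target
Product: 36 CNP0275292.4 (target)
Conditions: HF·pyridine, pyridine/THF, 0 °C → rt
Reagents that add atoms: none
Why: Fluoride cleaves the last silyl ether under buffered, weakly acidic conditions that should avoid acetyl migration and conjugate addition to the two acrylate-type alkenes.

**Compound list**

Names of intermediates are descriptive (germacrane locants); the SMILES carry the configuration.

1 | 2,3:5,6-di-O-isopropylidene-α-D-mannofuranose | O[C@H]1O[C@H]([C@H]2COC(C)(C)O2)[C@@H]3OC(C)(C)O[C@@H]31 | starting material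
2 | 2-C-(hydroxymethyl)-2,3:5,6-di-O-isopropylidene-D-mannofuranose | OC1O[C@H]([C@H]2COC(C)(C)O2)[C@@H]3OC(C)(C)O[C@@]31CO | intermediate
3 | 2-C-[(tert-butyldiphenylsilyloxy)methyl]-2,3:5,6-di-O-isopropylidene-D-mannofuranose | OC1O[C@H]([C@H]2COC(C)(C)O2)[C@@H]3OC(C)(C)O[C@@]31CO[Si](c4ccccc4)(c4ccccc4)C(C)(C)C | intermediate
4 | 1,2-dideoxy-3-C-[(tert-butyldiphenylsilyloxy)methyl]-3,4:6,7-di-O-isopropylidene-D-manno-hept-1-ynitol | C#C[C@@]1(CO[Si](c2ccccc2)(c2ccccc2)C(C)(C)C)OC(C)(C)O[C@H]1[C@H](O)[C@H]3COC(C)(C)O3 | intermediate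
5 | 1-C-triisopropylsilyl derivative of 4 | CC(C)[Si](C(C)C)(C(C)C)C#C[C@@]1(CO[Si](c2ccccc2)(c2ccccc2)C(C)(C)C)OC(C)(C)O[C@H]1[C@H](O)[C@H]3COC(C)(C)O3 | intermediate
6 | 5,6,7-triol from 5 (terminal acetonide removed) | CC(C)[Si](C(C)C)(C(C)C)C#C[C@@]1(CO[Si](c2ccccc2)(c2ccccc2)C(C)(C)C)OC(C)(C)O[C@H]1[C@H](O)[C@H](O)CO | intermediate
7 | C6 aldehyde (cis-dioxolane, CHO cis to alkynyl) | CC(C)[Si](C(C)C)(C(C)C)C#C[C@@]1(CO[Si](c2ccccc2)(c2ccccc2)C(C)(C)C)OC(C)(C)O[C@H]1C=O | intermediate
8 | methyl (Z)-3-iodoprop-2-enoate | COC(=O)/C=C\I | starting material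
9 | (Z)-γ-hydroxy enoate (5,6-anti) | CC(C)[Si](C(C)C)(C(C)C)C#C[C@@]1(CO[Si](c2ccccc2)(c2ccccc2)C(C)(C)C)OC(C)(C)O[C@H]1[C@@H](O)/C=C\C(=O)OC | intermediate
10 | butenolide (C6 γ-carbon, 5,6-anti) | CC(C)[Si](C(C)C)(C(C)C)C#C[C@@]1(CO[Si](c2ccccc2)(c2ccccc2)C(C)(C)C)OC(C)(C)O[C@H]1[C@H]3OC(=O)C=C3 | intermediate
11 | bromomagnesium enolate of the 7-vinyl lactone | CC(C)[Si](C(C)C)(C(C)C)C#C[C@@]1(CO[Si](c2ccccc2)(c2ccccc2)C(C)(C)C)OC(C)(C)O[C@H]1[C@H]3OC(O[Mg]Br)=C[C@@H]3C=C | intermediate
12 | 6,7-trans-7-vinyl-11-(hydroxymethyl) γ-lactone (7,11-trans) | CC(C)[Si](C(C)C)(C(C)C)C#C[C@@]1(CO[Si](c2ccccc2)(c2ccccc2)C(C)(C)C)OC(C)(C)O[C@H]1[C@H]3OC(=O)[C@@H](CO)[C@@H]3C=C | intermediate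
13 | C13 O-TBS ether of 12 | CC(C)[Si](C(C)C)(C(C)C)C#C[C@@]1(CO[Si](c2ccccc2)(c2ccccc2)C(C)(C)C)OC(C)(C)O[C@H]1[C@H]3OC(=O)[C@@H](CO[Si](C)(C)C(C)(C)C)[C@@H]3C=C | intermediate
14 | C8 aldehyde | CC(C)[Si](C(C)C)(C(C)C)C#C[C@@]1(CO[Si](c2ccccc2)(c2ccccc2)C(C)(C)C)OC(C)(C)O[C@H]1[C@H]3OC(=O)[C@@H](CO[Si](C)(C)C(C)(C)C)[C@@H]3C=O | intermediate
15 | C8 aldoxime | CC(C)[Si](C(C)C)(C(C)C)C#C[C@@]1(CO[Si](c2ccccc2)(c2ccccc2)C(C)(C)C)OC(C)(C)O[C@H]1[C@H]3OC(=O)[C@@H](CO[Si](C)(C)C(C)(C)C)[C@@H]3C=NO | intermediate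
16 | (4-methoxybenzyloxy)acetaldehyde | O=CCOCc1ccc(OC)cc1 | starting material
17 | rac-1-(4-methoxybenzyloxy)-3-methylbut-3-en-2-ol | C=C(C)C(O)COCc1ccc(OC)cc1 | intermediate
18 | (S)-1-(4-methoxybenzyloxy)-3-methylbut-3-en-2-ol | C=C(C)[C@H](O)COCc1ccc(OC)cc1 | intermediate
19 | C8 hydroximoyl chloride | CC(C)[Si](C(C)C)(C(C)C)C#C[C@@]1(CO[Si](c2ccccc2)(c2ccccc2)C(C)(C)C)OC(C)(C)O[C@H]1[C@H]3OC(=O)[C@@H](CO[Si](C)(C)C(C)(C)C)[C@@H]3C(Cl)=NO | intermediate
20 | C8 nitrile oxide | CC(C)[Si](C(C)C)(C(C)C)C#C[C@@]1(CO[Si](c2ccccc2)(c2ccccc2)C(C)(C)C)OC(C)(C)O[C@H]1[C@H]3OC(=O)[C@@H](CO[Si](C)(C)C(C)(C)C)[C@@H]3C#[N+][O-] | intermediate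
21 | (10R)-isoxazoline with (1R)-carbinol and CH2OPMB handle | CC(C)[Si](C(C)C)(C(C)C)C#C[C@@]1(CO[Si](c2ccccc2)(c2ccccc2)C(C)(C)C)OC(C)(C)O[C@H]1[C@H]3OC(=O)[C@@H](CO[Si](C)(C)C(C)(C)C)[C@@H]3C4=NO[C@](C)(C4)[C@H](O)COCc5ccc(OC)cc5 | intermediate
22 | 1,2-diol from 21 | CC(C)[Si](C(C)C)(C(C)C)C#C[C@@]1(CO[Si](c2ccccc2)(c2ccccc2)C(C)(C)C)OC(C)(C)O[C@H]1[C@H]3OC(=O)[C@@H](CO[Si](C)(C)C(C)(C)C)[C@@H]3C4=NO[C@](C)(C4)[C@H](O)CO | intermediate
23 | C1 aldehyde (TIPS-alkyne) | CC(C)[Si](C(C)C)(C(C)C)C#C[C@@]1(CO[Si](c2ccccc2)(c2ccccc2)C(C)(C)C)OC(C)(C)O[C@H]1[C@H]3OC(=O)[C@@H](CO[Si](C)(C)C(C)(C)C)[C@@H]3C4=NO[C@](C)(C4)C=O | intermediate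
24 | iodoalkyne aldehyde | IC#C[C@@]1(CO[Si](c2ccccc2)(c2ccccc2)C(C)(C)C)OC(C)(C)O[C@H]1[C@H]3OC(=O)[C@@H](CO[Si](C)(C)C(C)(C)C)[C@@H]3C4=NO[C@](C)(C4)C=O | intermediate
25 | ten-membered propargylic alcohol (isoxazoline-bridged cyclodecyne) | OC1C#C[C@@]2(CO[Si](c5ccccc5)(c5ccccc5)C(C)(C)C)OC(C)(C)O[C@H]2[C@H]3OC(=O)[C@@H](CO[Si](C)(C)C(C)(C)C)[C@@H]3C4=NO[C@]1(C)C4 | intermediate
26 | C1 O-TES ether of 25 | CC[Si](CC)(CC)OC1C#C[C@@]2(CO[Si](c5ccccc5)(c5ccccc5)C(C)(C)C)OC(C)(C)O[C@H]2[C@H]3OC(=O)[C@@H](CO[Si](C)(C)C(C)(C)C)[C@@H]3C4=NO[C@]1(C)C4 | intermediate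
27 | β-hydroxy ketone (C8 ketone, C10 tertiary alcohol) | CC[Si](CC)(CC)OC1C#C[C@@]2(CO[Si](c5ccccc5)(c5ccccc5)C(C)(C)C)OC(C)(C)O[C@H]2[C@H]3OC(=O)[C@@H](CO[Si](C)(C)C(C)(C)C)[C@@H]3C(=O)C[C@@]1(C)O | intermediate
28 | 8,10-anti diol (8R) | CC[Si](CC)(CC)OC1C#C[C@@]2(CO[Si](c5ccccc5)(c5ccccc5)C(C)(C)C)OC(C)(C)O[C@H]2[C@H]3OC(=O)[C@@H](CO[Si](C)(C)C(C)(C)C)[C@@H]3[C@H](O)C[C@@]1(C)O | intermediate
29 | C8 methacrylate | CC[Si](CC)(CC)OC1C#C[C@@]2(CO[Si](c5ccccc5)(c5ccccc5)C(C)(C)C)OC(C)(C)O[C@H]2[C@H]3OC(=O)[C@@H](CO[Si](C)(C)C(C)(C)C)[C@@H]3[C@H](OC(=O)C(C)=C)C[C@@]1(C)O | intermediate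
30 | C1 propargylic alcohol | OC1C#C[C@@]2(CO[Si](c5ccccc5)(c5ccccc5)C(C)(C)C)OC(C)(C)O[C@H]2[C@H]3OC(=O)[C@@H](CO[Si](C)(C)C(C)(C)C)[C@@H]3[C@H](OC(=O)C(C)=C)C[C@@]1(C)O | intermediate
31 | ynone (C1 ketone) | O=C1C#C[C@@]2(CO[Si](c5ccccc5)(c5ccccc5)C(C)(C)C)OC(C)(C)O[C@H]2[C@H]3OC(=O)[C@@H](CO[Si](C)(C)C(C)(C)C)[C@@H]3[C@H](OC(=O)C(C)=C)C[C@@]1(C)O | intermediate
32 | 3(2H)-furanone with C4/C5 acetonide, C13 OTBS, C15 OTBDPS | C=C(C)C(=O)O[C@@H]1C[C@@]2(C)OC(=CC2=O)[C@@]3(CO[Si](c5ccccc5)(c5ccccc5)C(C)(C)C)OC(C)(C)O[C@H]3[C@H]4OC(=O)[C@@H](CO[Si](C)(C)C(C)(C)C)[C@@H]41 | intermediate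
33 | C4,C5,C13-triol (C15 OTBDPS) | C=C(C)C(=O)O[C@@H]1C[C@@]2(C)OC(=CC2=O)[C@](O)(CO[Si](c5ccccc5)(c5ccccc5)C(C)(C)C)[C@@H](O)[C@H]3OC(=O)[C@@H](CO)[C@@H]31 | intermediate
34 | 5,13-di-O-acetate | C=C(C)C(=O)O[C@@H]1C[C@@]2(C)OC(=CC2=O)[C@](O)(CO[Si](c5ccccc5)(c5ccccc5)C(C)(C)C)[C@@H](OC(C)=O)[C@H]3OC(=O)[C@@H](COC(C)=O)[C@@H]31 | intermediate
35 | 15-O-TBDPS ether of the target | C=C(C)C(=O)O[C@@H]1C[C@@]2(C)OC(=CC2=O)[C@](O)(CO[Si](c5ccccc5)(c5ccccc5)C(C)(C)C)[C@@H](OC(C)=O)[C@H]3OC(=O)C(=C)[C@@H]31 | intermediate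
36 | CNP0275292.4 | C=C(C)C(=O)O[C@@H]1C[C@@]2(C)OC(=CC2=O)[C@](O)(CO)[C@@H](OC(C)=O)[C@H]2OC(=O)C(=C)[C@@H]21 | target

**Totals**

Total step count: 24. Longest linear sequence: 22 steps (steps 1–9 and 12–24, from 1); steps 10–11 make the allylic alcohol 18.

**Three steps most likely to fail**

1. Step 15, failure to close the ring. The alkynylchromium must reach a neopentyl aldehyde through a transition state that already holds the bent alkyne, the trans-lactone and the isoxazoline, so intermolecular addition (oligomers) or simple loss of iodine can win. The fallback generates the acetylide by soft deprotonation on a different precursor instead of by reductive metalation. It sets out from 23: AgF in MeCN followed by aqueous NH4Cl removes the alkynyl silyl group and should give the terminal alkyne aldehyde F1. Zn(OTf)2 and Et3N in toluene at 60 °C under high dilution (amine/zinc-triflate alkynylation of a non-enolizable aldehyde) then close the ring and come back to the route at 25.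

2. Step 12, poor facial selectivity at C10. The PMB ether oxygen can chelate magnesium together with the alkoxide and loosen the directing transition state, and a slow alkene addition lets nitrile oxide dimerization grow. The fallback replaces substrate control by reagent control. It sets out from 15: after the same chlorination the hydroximoyl chloride is added to 2-methylprop-2-en-1-ol, Et2Zn and diisopropyl tartrate (zinc-tartrate-mediated asymmetric nitrile oxide cycloaddition to an achiral allylic alcohol, the tartrate antipode being chosen in a model run to give 10R). This should give the primary alcohol isoxazoline F2, and Dess–Martin oxidation comes back to the route at 23.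

3. Step 18, wrong face of hydride delivery. The ten-membered ring may force the C7 side of the ketone into the axial position of the chair transition state, which would give the 8-epimer. The fallback uses the syn-selective reduction and then inverts. It sets out from 27: Et2BOMe and NaBH4 in THF/MeOH at −78 °C (Narasaka–Prasad reduction, external hydride on the boron chelate) should give the 8,10-syn diol F3. Mitsunobu esterification with methacrylic acid (PPh3, DIAD) inverts C8 and comes back to the route at 29.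

**Further compounds**

F1 | step 15 | terminal alkyne aldehyde | C#C[C@@]1(CO[Si](c2ccccc2)(c2ccccc2)C(C)(C)C)OC(C)(C)O[C@H]1[C@H]3OC(=O)[C@@H](CO[Si](C)(C)C(C)(C)C)[C@@H]3C4=NO[C@](C)(C4)C=O
F2 | step 12 | primary alcohol isoxazoline | CC(C)[Si](C(C)C)(C(C)C)C#C[C@@]1(CO[Si](c2ccccc2)(c2ccccc2)C(C)(C)C)OC(C)(C)O[C@H]1[C@H]3OC(=O)[C@@H](CO[Si](C)(C)C(C)(C)C)[C@@H]3C4=NO[C@](C)(C4)CO
F3 | step 18 | 8,10-syn diol | CC[Si](CC)(CC)OC1C#C[C@@]2(CO[Si](c5ccccc5)(c5ccccc5)C(C)(C)C)OC(C)(C)O[C@H]2[C@H]3OC(=O)[C@@H](CO[Si](C)(C)C(C)(C)C)[C@@H]3[C@@H](O)C[C@@]1(C)O
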